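## Structural features

The target is a flavanone: a benzene ring (ring A) fused to a dihydropyran-4-one (ring C), with a 2-hydroxy-6-methoxyphenyl group (ring B) on C2, the only stereocenter (S). Ring A is hexasubstituted and pentaoxygenated: O1 on C8a, methoxy groups on C6, C7 and C8, a free hydroxyl on C5 hydrogen-bonded to the C4 carbonyl, and C4 on C4a. Ring B is bonded through C1', which lies between two different oxygens (2'-OH and 6'-OMe), so C2 is a di-ortho-substituted, electron-rich benzylic C–O center with no neighbouring stereocenter to lean on. This center is fragile: under acid the C2–O1 bond can ionize to an oxygen-stabilized benzylic cation, under base ring C opens by retro-oxa-Michael reaction to a 2'-hydroxychalcone, and a free 2'-OH can divert such an enone to a flavylium ion; each path erases the configuration. Two phenols (5-OH, 2'-OH) must end free beside four methoxy groups, so the oxygens have to be differentiated by construction. The real difficulty is to make the O1 linkage of the crowded, labile C2 with full stereochemical fidelity while assembling the fully substituted ring A. The key step exploits the para relation of the oxygens on C5 and C8: ring A is a masked para-quinone, and in its dearomatized (quinone monoketal) form C8a is the beta carbon of both the ring carbonyl (C5) and the C4 ketone, an electrophile for the oxygen already on C2.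

## Logic of the disconnections

12 ⇒ 11. The bond cut is O2'–CH2Ph: a benzyl group is placed on the ring B phenol. Ring B must be inert while ring A is oxidized, and the mask must come off without acid or base, which would ionize or open C2–O1. The cost is one step. The forward step must cleave the ether benzylic C–O bond and spare the other benzylic C–O bond (C2–O1) and the C4 ketone.

11 ⇒ 8 (key disconnection, through 10 and 9). The bond cut is O1–C8a, and C8a returns to a C–H. The oxygen that becomes O1 stays on C2 as the secondary hydroxyl of an open-chain aldol; the phenolic oxygen of 8 is O5, not O1. In one sentence: 11 is made by attack of the C2 carbinol oxygen of 8 on C8a of ring A after oxidative dearomatization of that ring. That sentence does not fit the customary route, in which a ring A phenol oxygen attacks C2 of an enone. The gain is threefold. Ring C is opened to an acyclic precursor. Ring A drops from five oxygens to four and so derives from symmetric 3. The 5-OH/8-OMe differentiation is built in (phenol oxygen versus ketal carbon), and C2–O becomes a spectator bond that is neither made nor broken after the stereocenter exists. The forward step must oxidize ring A chemoselectively to a species electrophilic at C8a (9), a hindered secondary alcohol must add 6-endo (10), and aromatization must keep exactly one alkoxy group on C8.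

8 ⇒ 2 + 6. The bond cut is C2–C3 (aldol). This divides the molecule into two aromatic halves of similar size and places the creation of C2 in a kinetically controlled, catalyst-controlled C–C bond formation with no reversible C–O chemistry at C2. The forward step must add to the Si face of a di-ortho-substituted aldehyde and must avoid dehydration of the product.

6 ⇒ 5 ⇒ 3 (through 4). The bonds cut are the two O–Si bonds of 6, then C4–C4a (acylation), with the methyl group on O5 restored. Compound 3 has only one kind of ring C–H, so the acylation has no regiochemical question. The chelate between the new carbonyl and its ortho methoxy group singles out the future O5 for demethylation. The forward step must stop after one ether cleavage.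

2 ⇒ 1. The bond cut is O–CH2Ph. The forward step is a phenol alkylation on a commercial aldehyde that already carries the 2'-O/6'-OMe differentiation of ring B.

## Other disconnections considered

Alternative 1: (the first that comes to mind) cut O1–C2 and C2=C3.
- Forward: Claisen–Schmidt condensation of 1-(2-hydroxy-3,4,5,6-tetramethoxyphenyl)ethan-1-one A1 with 2 gives the 2'-hydroxychalcone A2. Base- or bifunctional-organocatalyst-mediated 6-endo oxa-Michael closure gives the 5-O-methyl flavanone A3, followed by cleavage of the 5-O-methyl and benzyl groups.
- Grounds for preferring the chosen plan: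
  - A1 already needs all five ring A oxygens, so it costs several steps from a tetraoxygenated arene.
  - In A2 both aryl groups are di-ortho-substituted, the enone is twisted, and the beta carbon is shielded by the two ortho substituents of ring B. Closure is slow and reversible.
  - Any catalyst basic enough to close the ring also reopens it, so C2 is under thermodynamic control and enantioselectivity rests on a reversible step.
  - A late chelation-controlled demethylation is still needed.
  - The chosen plan never passes through an enone, and sets C2 in an irreversible C–C bond formation.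

Alternative 2: cut C2–C1'.
- Forward: catalytic asymmetric conjugate addition of [2-(benzyloxy)-6-methoxyphenyl]boronic acid A5 to 5,6,7,8-tetramethoxy-4H-chromen-4-one A4, giving A3. The catalyst would be Pd(OCOCF3)2 with a chiral pyridine-oxazoline ligand, or a chiral diene complex of monovalent rhodium.
- Grounds for preferring the chosen plan:
  - The aryl group to be transferred carries two ortho oxygens. Such boronic acids protodeboronate quickly, and transmetalation and migratory insertion are slow.
  - The accepting carbon is flanked by O1 and lies on a chromone that is a weak acceptor, made weaker by four donor groups.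
  - The step most likely to fail is therefore the only stereo-defining one.
  - A4 also presupposes the pentaoxygenated ketone A1.

Alternative 3: cut C2–C3 by carbenoid C–H insertion.
- Forward: 2-diazo-1-(2-{[2-(benzyloxy)-6-methoxyphenyl]methoxy}-3,4,5,6-tetramethoxyphenyl)ethan-1-one A6 is made from A1 by etherification and diazo transfer. With Rh2(OAc)4 or a chiral dirhodium tetracarboxylate, 1,6-insertion of the carbenoid into the benzylic ether C–H would close ring C and set C2 in one step, giving A3.
- Grounds for preferring the chosen plan:
  - The route is short, but an acceptor-only carbenoid next to an aryl ether oxygen is expected to form the five-membered oxonium ylide first.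
  - That ylide should undergo a [1,2]-benzyl (Stevens) shift to the benzofuranone A7, since an electron-rich benzyl group migrates well.
  - Insertion into the C–H bonds of the neighbouring O-methyl group competes.
  - Enantiocontrol in six-membered-ring insertions of such diazoketones is weak.
  - The pentaoxygenated ring must again be made first.

Key step: step 5

Assumption: 1 and 3 are taken as catalogue compounds. The facial sense of the catalytic aldol addition is not presumed for this di-ortho-substituted aldehyde, so the catalyst antipode is specified by the face it must attack (Si face of 2, which gives the S carbinol).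

## Route

Step 1
Reactants: 1 2-hydroxy-6-methoxybenzaldehyde
Product: 2 2-(benzyloxy)-6-methoxybenzaldehyde
Conditions: BnBr (1.1 equiv), K2CO3, DMF, rt
Reagents that add atoms: benzyl bromide, BrCc1ccccc1
Why: Williamson ether synthesis (SN2 of the phenoxide on a benzylic bromide); the aldehyde is untouched and the benzyl ether masks the ring B phenol against the later oxidation.

Step 2
Reactants: 3 1,2,3,4-tetramethoxybenzene
Product: 5 1-(2-hydroxy-3,4,5-trimethoxyphenyl)ethan-1-one, via tetramethoxyacetophenone 4 (not isolated)
Conditions: AcCl (1.1 equiv), AlCl3 (2.5 equiv), CH2Cl2, 0 °C to rt; aqueous work-up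
Reagents that add atoms: acetyl chloride, CC(Cl)=O
Why: Friedel–Crafts acylation at the only kind of ring C–H of symmetric 3 gives 4; AlCl3 held in a six-membered chelate between the new carbonyl and the ortho methoxy group then cleaves that methyl ether alone (chloride attack on the activated O–CH3), and the chelated phenol of 5 is the future 5-OH.

Step 3
Reactants: 5 1-(2-hydroxy-3,4,5-trimethoxyphenyl)ethan-1-one
Product: 6 trimethyl[(1-{3,4,5-trimethoxy-2-[(trimethylsilyl)oxy]phenyl}ethenyl)oxy]silane
Conditions: Me3SiOTf (2.3 equiv), Et3N (3 equiv), CH2Cl2, 0 °C; pentane extraction, used directly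
Reagents that add atoms: trimethylsilyl trifluoromethanesulfonate, C[Si](C)(C)OS(=O)(=O)C(F)(F)F
Why: Soft enolization of the methyl ketone by silyl triflate and amine gives the terminal enol silane (no regiochemical issue) and silylates the phenol transiently, so that neither a proton source nor a chelating phenol is present in the aldol step.

Step 4
Reactants: 2 2-(benzyloxy)-6-methoxybenzaldehyde; 6 trimethyl[(1-{3,4,5-trimethoxy-2-[(trimethylsilyl)oxy]phenyl}ethenyl)oxy]silane
Product: 8 (3S)-3-[2-(benzyloxy)-6-methoxyphenyl]-3-hydroxy-1-(2-hydroxy-3,4,5-trimethoxyphenyl)propan-1-one, via trichlorosilyl aldolate 7 (not isolated)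
Conditions: SiCl4 (1.5 equiv), chiral bisphosphoramide derived from N,N'-dimethyl-1,1'-binaphthyl-2,2'-diamine (pentane-1,5-diyl linked, 5–10 mol %, antipode chosen for Si-face attack), i-Pr2NEt (0.1 equiv), CH2Cl2, −78 °C; sat. aq. NaHCO3, rt
Reagents that add atoms: none
Why: Lewis-base-activated Mukaiyama aldol addition: the phosphoramide ionizes SiCl4 to a chiral trichlorosilyl cation that binds the aldehyde, and the enol silane should add through an open transition state to the Si face (catalyst control), giving the S carbinol as its silyl ether 7. The bicarbonate work-up hydrolyses both O–Si bonds under conditions too mild to dehydrate the aldol.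

Step 5
Reactants: 8 (3S)-3-[2-(benzyloxy)-6-methoxyphenyl]-3-hydroxy-1-(2-hydroxy-3,4,5-trimethoxyphenyl)propan-1-one
Product: 11 (2S)-2-[2-(benzyloxy)-6-methoxyphenyl]-5-hydroxy-6,7,8-trimethoxy-2,3-dihydro-4H-chromen-4-one, via quinone monoketal 9 (not isolated), via ketal adduct 10 (not isolated)
Conditions: PhI(OAc)2 (1.05 equiv), MeOH, 0 °C, 20 min; evaporate with toluene; CH2Cl2, Et3N (0.2 equiv), 0 °C to rt; AcOH quench
Reagents that add atoms: methanol, CO (enters as one of the two methoxy groups on the ketal carbon of 9; one of the two is lost again on aromatization)
Why: PhI(OAc)2 exchanges an acetate for the chelated phenol of 8, and two-electron oxidation with capture by methanol at the methoxy-bearing para carbon gives the acyl quinone monoketal 9 (oxidative dearomatization of a para-methoxyphenol by a trivalent iodine reagent; attack at the ortho methoxy carbon would give an isomeric ketal that should funnel to the same product). In 9 the only ring CH (the future C8a) is the beta carbon of both the dienone carbonyl and the C4 ketone, an alkylidene-1,3-dicarbonyl acceptor, and once methanol is removed the C2 carbinol should add to it in a 6-endo-trig oxa-Michael reaction, closing ring C through O1–C8a (the polarity-reversed counterpart of the chalcone cyclization) to the chelated enol 10. Loss of one methoxy group of the adjacent ketal carbon as methanol then re-aromatizes ring A irreversibly, so that the former phenol becomes the hydrogen-bonded 5-OH, the ketal carbon becomes C8–OMe and O1 is the oxygen installed in the aldol step. The closest known reaction types are the conjugate addition–aromatization of O-nucleophiles with quinone monoketals and the dearomatization/intramolecular oxa-Michael cascades of phenols with tethered alcohols. No new stereocenter survives (C8a of 10 is lost on aromatization), and C2 keeps its S configuration because its C–O bond is never broken and neither a benzylic cation nor an enone intervenes. The step needs chemoselective oxidation of ring A, secured by the benzyl mask on ring B, by the inertness of aryl ethers to PhI(OAc)2 in methanol, and by one equivalent of oxidant that is consumed before the product phenol exists. It also needs intra- over intermolecular conjugate addition, secured by exchanging methanol for CH2Cl2 before the amine trigger and by the six-membered transition state.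

Step 6
Reactants: 11 (2S)-2-[2-(benzyloxy)-6-methoxyphenyl]-5-hydroxy-6,7,8-trimethoxy-2,3-dihydro-4H-chromen-4-one
Product: 12 (2S)-5-hydroxy-2-(2-hydroxy-6-methoxyphenyl)-6,7,8-trimethoxy-2,3-dihydro-4H-chromen-4-one
Conditions: H2 (1 atm), 10% Pd/C, EtOAc, rt
Reagents that add atoms: none
Why: Hydrogenolysis of the aryl benzyl ether under neutral conditions; the chelated aryl ketone and the hindered C2–O1 bond should react much more slowly, and the absence of acid and base leaves C2 (S) untouched.

## Compound list

1 | 2-hydroxy-6-methoxybenzaldehyde | COc1cccc(O)c1C=O | starting material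
2 | 2-(benzyloxy)-6-methoxybenzaldehyde | COc1cccc(OCc2ccccc2)c1C=O | intermediate
3 | 1,2,3,4-tetramethoxybenzene | COc1ccc(OC)c(OC)c1OC | starting material
4 | 1-(2,3,4,5-tetramethoxyphenyl)ethan-1-one (not isolated) | CC(=O)c1cc(OC)c(OC)c(OC)c1OC | intermediate
5 | 1-(2-hydroxy-3,4,5-trimethoxyphenyl)ethan-1-one | CC(=O)c1cc(OC)c(OC)c(OC)c1O | intermediate
6 | trimethyl[(1-{3,4,5-trimethoxy-2-[(trimethylsilyl)oxy]phenyl}ethenyl)oxy]silane | C=C(O[Si](C)(C)C)c1cc(OC)c(OC)c(OC)c1O[Si](C)(C)C | intermediate
7 | (3S)-3-[2-(benzyloxy)-6-methoxyphenyl]-3-[(trichlorosilyl)oxy]-1-{3,4,5-trimethoxy-2-[(trimethylsilyl)oxy]phenyl}propan-1-one (not isolated) | COc1cccc(OCc2ccccc2)c1[C@@H](O[Si](Cl)(Cl)Cl)CC(=O)c1cc(OC)c(OC)c(OC)c1O[Si](C)(C)C | intermediate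
8 | (3S)-3-[2-(benzyloxy)-6-methoxyphenyl]-3-hydroxy-1-(2-hydroxy-3,4,5-trimethoxyphenyl)propan-1-one | COc1cccc(OCc2ccccc2)c1[C@@H](O)CC(=O)c1cc(OC)c(OC)c(OC)c1O | intermediate
9 | 6-{(3S)-3-[2-(benzyloxy)-6-methoxyphenyl]-3-hydroxypropanoyl}-2,3,4,4-tetramethoxycyclohexa-2,5-dien-1-one (not isolated) | COc1cccc(OCc2ccccc2)c1[C@@H](O)CC(=O)C1=CC(OC)(OC)C(OC)=C(OC)C1=O | intermediate
10 | (2S)-2-[2-(benzyloxy)-6-methoxyphenyl]-5-hydroxy-6,7,8,8-tetramethoxy-2,3,8,8a-tetrahydro-4H-chromen-4-one (enol form, C8a configuration not defined, not isolated) | COc1cccc(OCc2ccccc2)c1[C@@H]1CC(=O)C2=C(O)C(OC)=C(OC)C(OC)(OC)C2O1 | intermediate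
11 | (2S)-2-[2-(benzyloxy)-6-methoxyphenyl]-5-hydroxy-6,7,8-trimethoxy-2,3-dihydro-4H-chromen-4-one | COc1cccc(OCc2ccccc2)c1[C@@H]1CC(=O)c2c(O)c(OC)c(OC)c(OC)c2O1 | intermediate
12 | (2S)-5-hydroxy-2-(2-hydroxy-6-methoxyphenyl)-6,7,8-trimethoxy-2,3-dihydro-4H-chromen-4-one | COc1cccc(O)c1[C@@H]1CC(=O)c2c(O)c(OC)c(OC)c(OC)c2O1 | target

## Step count and least certain steps

Total step count: 6. Longest linear sequence: 5 steps (3 → 5 → 6 → 8 → 11 → 12; step 1 is a one-step side branch).

Step 5 (key step). What may go wrong: capture of the dearomatized ring at C8a by the solvent alcohol or adventitious water in place of the C2 carbinol, which is a hindered nucleophile because of the di-ortho-substituted ring B. Loss of water from the aldol unit, followed by closure through the phenol oxygen at C2, would give the wrong ring fusion without stereocontrol. Fallback: the same O1–C8a bond is made by halogenation and metal-catalysed C–O coupling instead of dearomatization; it sets out from 5 and returns at 11. Bromination of the single ring C–H of 5 (N-bromosuccinimide, MeCN, 0 °C) gives 1-(2-bromo-6-hydroxy-3,4,5-trimethoxyphenyl)ethan-1-one F1. Silylation as in step 3 gives {[1-(2-bromo-3,4,5-trimethoxy-6-[(trimethylsilyl)oxy]phenyl)ethenyl]oxy}trimethylsilane F2. Aldol addition to 2 as in step 4 gives (3S)-3-[2-(benzyloxy)-6-methoxyphenyl]-1-(2-bromo-6-hydroxy-3,4,5-trimethoxyphenyl)-3-hydroxypropan-1-one F3. Intramolecular aryl etherification (Pd(OAc)2, 2-(di-tert-butylphosphino)-1,1'-binaphthyl, Cs2CO3, toluene, 65 °C) then gives 11; zerovalent palladium inserts into C–Br, the alkoxide binds, and C–O reductive elimination proceeds with retention at C2.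

Step 4. What may go wrong: low conversion and poor facial selectivity, because the di-ortho-substituted aldehyde binds poorly in the chiral pocket of the silyl cation, and dehydration of the aldol on acidic silica. The configuration of 8 is to be assigned (MTPA esters), not presumed. Fallback: resolution instead of asymmetric catalysis; it sets out from 5 and 2 and returns at 8. The dilithium dianion of 5 (LDA, 2.2 equiv, THF, −78 °C) adds to 2 to give the racemic aldol, that is 8 together with (3R)-3-[2-(benzyloxy)-6-methoxyphenyl]-3-hydroxy-1-(2-hydroxy-3,4,5-trimethoxyphenyl)propan-1-one F4. Preparative chiral-phase chromatography delivers 8, and F4 is returned to 5 and 2 by base-induced retro-aldol cleavage.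

Step 2. What may go wrong: cleavage of a second methyl ether (the one next to the aluminium phenoxide) or incomplete cleavage, leading to mixtures. Fallback: directed metalation instead of electrophilic substitution, with the ether cleavage as a separate operation; it sets out from 3 and returns at 5. Ortho-lithiation (n-BuLi, TMEDA, THF, 0 °C) gives (2,3,4,5-tetramethoxyphenyl)lithium F5, which with N-methoxy-N-methylacetamide gives 4, now isolated. BCl3 (1.1 equiv, CH2Cl2, −78 °C) then removes only the methyl group chelated to the carbonyl and gives 5.

Step 6. What may go wrong: over-reduction, that is hydrogenolysis of the benzylic C2–O1 bond with ring opening, or reduction of the C4 ketone. Fallback: non-reductive Lewis-acid debenzylation; it sets out from 11 and returns at 12 with no new compound (F0). BCl3 with pentamethylbenzene as benzyl-cation scavenger in CH2Cl2 at −78 °C should spare the chelated 5-OH and the non-chelated methyl ethers at this temperature.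

## Further compounds

F1 | step 5 | 1-(2-bromo-6-hydroxy-3,4,5-trimethoxyphenyl)ethan-1-one | CC(=O)c1c(Br)c(OC)c(OC)c(OC)c1O
F2 | step 5 | {[1-(2-bromo-3,4,5-trimethoxy-6-[(trimethylsilyl)oxy]phenyl)ethenyl]oxy}trimethylsilane | C=C(O[Si](C)(C)C)c1c(Br)c(OC)c(OC)c(OC)c1O[Si](C)(C)C
F3 | step 5 | (3S)-3-[2-(benzyloxy)-6-methoxyphenyl]-1-(2-bromo-6-hydroxy-3,4,5-trimethoxyphenyl)-3-hydroxypropan-1-one | COc1cccc(OCc2ccccc2)c1[C@@H](O)CC(=O)c1c(Br)c(OC)c(OC)c(OC)c1O
F4 | step 4 | (3R)-3-[2-(benzyloxy)-6-methoxyphenyl]-3-hydroxy-1-(2-hydroxy-3,4,5-trimethoxyphenyl)propan-1-one | COc1cccc(OCc2ccccc2)c1[C@H](O)CC(=O)c1cc(OC)c(OC)c(OC)c1O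
F5 | step 2 | (2,3,4,5-tetramethoxyphenyl)lithium | [Li]c1cc(OC)c(OC)c(OC)c1OC
F0 | step 6 | none | none
A1 | alternative 1 | 1-(2-hydroxy-3,4,5,6-tetramethoxyphenyl)ethan-1-one | CC(=O)c1c(O)c(OC)c(OC)c(OC)c1OC
A2 | alternative 1 | (2E)-3-[2-(benzyloxy)-6-methoxyphenyl]-1-(2-hydroxy-3,4,5,6-tetramethoxyphenyl)prop-2-en-1-one | COc1cccc(OCc2ccccc2)c1/C=C/C(=O)c1c(O)c(OC)c(OC)c(OC)c1OC
A3 | alternative 1 | (2S)-2-[2-(benzyloxy)-6-methoxyphenyl]-5,6,7,8-tetramethoxy-2,3-dihydro-4H-chromen-4-one | COc1cccc(OCc2ccccc2)c1[C@@H]1CC(=O)c2c(OC)c(OC)c(OC)c(OC)c2O1
A4 | alternative 2 | 5,6,7,8-tetramethoxy-4H-chromen-4-one | O=c1ccoc2c(OC)c(OC)c(OC)c(OC)c12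
A5 | alternative 2 | [2-(benzyloxy)-6-methoxyphenyl]boronic acid | COc1cccc(OCc2ccccc2)c1B(O)O
A6 | alternative 3 | 2-diazo-1-(2-{[2-(benzyloxy)-6-methoxyphenyl]methoxy}-3,4,5,6-tetramethoxyphenyl)ethan-1-one | COc1cccc(OCc2ccccc2)c1COc1c(OC)c(OC)c(OC)c(OC)c1C(=O)C=[N+]=[N-]
A7 | alternative 3 | 2-{[2-(benzyloxy)-6-methoxyphenyl]methyl}-4,5,6,7-tetramethoxy-1-benzofuran-3(2H)-one | COc1cccc(OCc2ccccc2)c1CC1Oc2c(OC)c(OC)c(OC)c(OC)c2C1=O
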